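## Retrosynthetic overview

1. The C1–C14 bond and the 14-membered ring are made last, by a nickel-catalysed, carbene-controlled exo-selective reductive cyclization of a terminal ynal; this also sets C14 and the exocyclic methylene.
2. The C7–C8 bond and the lactone come from a chromium-catalysed asymmetric 2-(methoxycarbonyl)allylation that joins fragment A (C1–C7 α-silyloxy aldehyde) to fragment B (C8–C14 epoxy allyl bromide), followed by lactonization.
3. Fragment B: pent-4-yn-1-ol, AlMe3 and oxirane (carboalumination), methyl propiolate (vinylalumination), Shi epoxidation, SN2′ bromination.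
4. Fragment A: hept-6-yn-2-one and vinyl Grignard; C5 by organocatalytic transfer hydrogenation, C6 by proline-catalysed aminoxylation.
5. Ring order: oxirane (on fragment B), then lactone (fragment union), then the 14-membered carbocycle.

Locants used below: C1 = ring carbon bearing the exocyclic CH2, C2–C4 = CH2, C5 = CHMe, C6 = CHOH, C7 = lactone CH–O, C8 = lactone CH, C9 = CH2, C10/C11 = oxirane CH/CMe, C12–C13 = CH2, C14 = CHOH. The target is 5S,6R,7R,8S,10R,11R,14R, with a cis-fused lactone and a trans (E-derived) oxirane.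

Assumption: apart from the carbene of step 17, whose enantiomer is chosen by trial, each chiral catalyst follows its published facial model; the enantiomer named is the one expected to give the configuration drawn, and its antipode is used if the observed sense is opposite.

## Route

Step 1
Reactants: 1 hept-6-yn-2-one; 2 vinylmagnesium bromide
Product: 3 (3RS)-3-methyloct-1-en-7-yn-3-ol
Conditions: CH2=CHMgBr (1.3 equiv), THF, −78 → 0 °C; sat. aq. NH4Cl
Reagents that add atoms: none
Why: Grignard 1,2-addition to the ketone is much faster than deprotonation of the terminal alkyne at low temperature; the carbinol is racemic and its stereocentre is erased in step 2.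

Step 2
Reactants: 3 (3RS)-3-methyloct-1-en-7-yn-3-ol
Product: 4 3-methyloct-2-en-7-ynal (2E/2Z mixture)
Conditions: pyridinium chlorochromate (C5H5NH)[CrO3Cl] (2.5 equiv), SiO2, CH2Cl2, rt
Reagents that add atoms: pyridinium chlorochromate, [O-][Cr](=O)(=O)Cl.c1cc[nH+]cc1
Why: Babler–Dauben oxidative transposition: the tertiary allylic chromate ester undergoes a [3,3] shift and the primary ester is oxidized to the β-methyl enal; the E/Z ratio does not matter for step 3.

Step 3
Reactants: 4 3-methyloct-2-en-7-ynal (2E/2Z mixture)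
Product: 5 (3S)-3-methyloct-7-ynal
Conditions: (S)-2-tert-butyl-3-methylimidazolidin-4-one·CCl3CO2H (20 mol%), diethyl 2,6-dimethyl-1,4-dihydropyridine-3,5-dicarboxylate (1.2 equiv), CHCl3, −30 °C
Reagents that add atoms: none
Why: MacMillan iminium-catalysed transfer hydrogenation: E and Z iminium ions interconvert and hydride adds to the β-carbon on the face left open by the tert-butyl group, which sets C5 as S.

Step 4
Reactants: 5 (3S)-3-methyloct-7-ynal
Product: 7 (2R,3S)-2-(anilinooxy)-3-methyloct-7-yn-1-ol, via aminoxy aldehyde 6 (not isolated)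
Conditions: PhNO (1.0 equiv, slow addition), L-proline (20 mol%), CHCl3, 4 °C; then NaBH4, EtOH, 0 °C
Reagents that add atoms: nitrosobenzene, O=Nc1ccccc1
Why: Proline-catalysed α-aminoxylation: the enamine of L-proline takes the oxygen of PhNO on one face under catalyst control and sets C6 as R; NaBH4 traps the labile aldehyde.

Step 5
Reactants: 7 (2R,3S)-2-(anilinooxy)-3-methyloct-7-yn-1-ol
Product: 8 (2R,3S)-3-methyloct-7-yne-1,2-diol
Conditions: Zn dust (5 equiv), AcOH–THF, rt
Reagents that add atoms: none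
Why: Reductive N–O cleavage by zinc removes the aniline residue without touching the alkyne or either stereocentre.

Step 6
Reactants: 8 (2R,3S)-3-methyloct-7-yne-1,2-diol
Product: 9 (2R,3S)-3-methyl-1,2-bis[(triethylsilyl)oxy]oct-7-yne
Conditions: Et3SiCl (2.5 equiv), imidazole, DMAP (cat.), CH2Cl2, 0 °C → rt
Reagents that add atoms: chlorotriethylsilane, CC[Si](Cl)(CC)CC
Why: Standard silylation of both hydroxyls; no stereocentre is touched.

Step 7
Reactants: 9 (2R,3S)-3-methyl-1,2-bis[(triethylsilyl)oxy]oct-7-yne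
Product: 10 (2R,3S)-3-methyl-2-[(triethylsilyl)oxy]oct-7-ynal
Conditions: (COCl)2 (4 equiv), DMSO (8 equiv), CH2Cl2, −78 → −40 °C; Et3N, −78 °C → rt
Reagents that add atoms: none
Why: Under Swern conditions the primary SiEt3 ether is cleaved by the chlorosulfonium salt and oxidized in situ while the secondary SiEt3 ether survives (selective oxidative desilylation); the cold amine step does not epimerize C6.

Step 8
Reactants: 11 pent-4-yn-1-ol
Product: 12 1-methoxy-4-[(pent-4-yn-1-yloxy)methyl]benzene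
Conditions: NaH (1.05 equiv), THF–DMF, 0 °C; 4-MeOC6H4CH2Cl, Bu4NI (cat.), rt
Reagents that add atoms: 4-methoxybenzyl chloride, COc1ccc(CCl)cc1
Why: Williamson etherification; the alkoxide forms in preference to the acetylide.

Step 9
Reactants: 12 1-methoxy-4-[(pent-4-yn-1-yloxy)methyl]benzene; 13 oxirane
Product: 16 (3E)-7-[(4-methoxybenzyl)oxy]-4-methylhept-3-en-1-ol, via alkenylalane 14 (not isolated), via lithium alanate 15 (not isolated)
Conditions: AlMe3 (2.5 equiv), Cp2ZrCl2 (0.25 equiv), CH2Cl2, 0 °C → rt; volatiles removed; n-BuLi (1.0 equiv), hexane–THF, −78 → 0 °C; oxirane (3 equiv), 0 °C → rt; aq. KNaC4H4O6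
Reagents that add atoms: trimethylaluminium, C[Al](C)C
Why: Negishi zirconium-catalysed carboalumination adds methyl and aluminium syn across the alkyne (methyl on the internal carbon, E-alkenylalane), and the alanate opens oxirane with retention of the alkene geometry.

Step 10
Reactants: 16 (3E)-7-[(4-methoxybenzyl)oxy]-4-methylhept-3-en-1-ol
Product: 17 (3E)-7-[(4-methoxybenzyl)oxy]-4-methylhept-3-enal
Conditions: Dess–Martin periodinane (1.2 equiv), pyridine, CH2Cl2, 0 °C, 30 min; used crude at once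
Reagents that add atoms: none
Why: Buffered, cold Dess–Martin oxidation gives the β,γ-unsaturated aldehyde without migration of the double bond into conjugation.

Step 11
Reactants: 17 (3E)-7-[(4-methoxybenzyl)oxy]-4-methylhept-3-enal; 18 methyl propiolate
Product: 20 methyl (5E)-3-hydroxy-9-[(4-methoxybenzyl)oxy]-6-methyl-2-methylidenenon-5-enoate (racemic at C3), via vinylalane 19 (not isolated)
Conditions: i-Bu2AlH (1.4 equiv), N-methylmorpholine N-oxide (1.5 equiv), THF, 0 °C; 18 (1.5 equiv), 0 °C, 1 h; then 17, 0 °C → rt; aq. KNaC4H4O6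
Reagents that add atoms: none
Why: Vinylalumination: hydroalumination of the propiolate gives the α-aluminoacrylate, which adds to the aldehyde without base (Baylis–Hillman-type adduct), so the β,γ-alkene stays in place; the new carbinol is racemic and is erased in step 13.

Step 12
Reactants: 20 methyl (5E)-3-hydroxy-9-[(4-methoxybenzyl)oxy]-6-methyl-2-methylidenenon-5-enoate
Product: 21 methyl 3-hydroxy-4-{(2R,3R)-3-[3-[(4-methoxybenzyl)oxy]propyl]-3-methyloxiran-2-yl}-2-methylidenebutanoate (1:1 at C3)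
Conditions: D-fructose-derived Shi ketone (0.3 equiv), KHSO5 (as 2KHSO5·KHSO4·K2SO4, 1.4 equiv), K2CO3, Bu4NHSO4 (cat.), MeCN–CH2(OMe)2–aq. Na2B4O7 buffer (pH 10.5), 0 °C
Reagents that add atoms: potassium peroxymonosulfate, [K+].[O-]S(=O)(=O)OO
Why: Shi asymmetric epoxidation: the chiral dioxirane attacks only the electron-rich E-trisubstituted alkene through the spiro transition state and sets C10 and C11 as R,R; the acrylate is inert.

Step 13
Reactants: 21 methyl 3-hydroxy-4-{(2R,3R)-3-[3-[(4-methoxybenzyl)oxy]propyl]-3-methyloxiran-2-yl}-2-methylidenebutanoate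
Product: 22 methyl (2Z)-2-(bromomethyl)-4-{(2R,3R)-3-[3-[(4-methoxybenzyl)oxy]propyl]-3-methyloxiran-2-yl}but-2-enoate
Conditions: N-bromosuccinimide (1.5 equiv), Me2S (1.8 equiv), CH2Cl2, −20 → 0 °C
Reagents that add atoms: N-bromosuccinimide, O=C1CCC(=O)N1Br
Why: Corey–Kim-type activation of the allylic alcohol and SN2′ delivery of bromide give the thermodynamically favoured Z-2-(bromomethyl)enoate under non-acidic conditions that spare the oxirane; both C3 epimers converge.

Step 14
Reactants: 10 (2R,3S)-3-methyl-2-[(triethylsilyl)oxy]oct-7-ynal; 22 methyl (2Z)-2-(bromomethyl)-4-{(2R,3R)-3-[3-[(4-methoxybenzyl)oxy]propyl]-3-methyloxiran-2-yl}but-2-enoate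
Product: 25 (4S,5R)-4-({(2R,3R)-3-[3-[(4-methoxybenzyl)oxy]propyl]-3-methyloxiran-2-yl}methyl)-3-methylidene-5-[(1R,2S)-2-methyl-1-[(triethylsilyl)oxy]hept-6-yn-1-yl]oxolan-2-one, via silyl ether 23 (not isolated), via hydroxy ester 24 (not isolated)
Conditions: CrCl2 (10 mol%), Nakada-type (R,R)-1,8-bis(4-isopropyl-4,5-dihydrooxazol-2-yl)-9H-carbazole ligand (12 mol%), 1,8-bis(dimethylamino)naphthalene (20 mol%), Mn powder (2 equiv), Me3SiCl (1.5 equiv), THF, rt; aq. citric acid; then pyridinium p-toluenesulfonate (5 mol%), CH2Cl2, rt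
Reagents that add atoms: none
Why: Catalytic asymmetric Nozaki–Hiyama-type 2-(alkoxycarbonyl)allylation: the allylchromium from the Z-bromide adds through a chair transition state (C7/C8 syn, hence the cis-lactone), the chiral ligand directs attack to the Re face of the aldehyde (C7 R, C8 S, 6,7-syn against the Felkin preference of the substrate), and the γ-hydroxy ester lactonizes.

Step 15
Reactants: 25 (4S,5R)-4-({(2R,3R)-3-[3-[(4-methoxybenzyl)oxy]propyl]-3-methyloxiran-2-yl}methyl)-3-methylidene-5-[(1R,2S)-2-methyl-1-[(triethylsilyl)oxy]hept-6-yn-1-yl]oxolan-2-one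
Product: 26 (4S,5R)-4-{[(2R,3R)-3-(3-hydroxypropyl)-3-methyloxiran-2-yl]methyl}-3-methylidene-5-[(1R,2S)-2-methyl-1-[(triethylsilyl)oxy]hept-6-yn-1-yl]oxolan-2-one
Conditions: DDQ (1.3 equiv), CH2Cl2–pH 7 phosphate buffer (10:1), 0 °C
Reagents that add atoms: none
Why: Oxidative cleavage of the 4-methoxybenzyl ether by DDQ under buffered conditions leaves the silyl ether, oxirane, alkyne and α-methylene lactone intact.

Step 16
Reactants: 26 (4S,5R)-4-{[(2R,3R)-3-(3-hydroxypropyl)-3-methyloxiran-2-yl]methyl}-3-methylidene-5-[(1R,2S)-2-methyl-1-[(triethylsilyl)oxy]hept-6-yn-1-yl]oxolan-2-one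
Product: 27 (4S,5R)-3-methylidene-4-{[(2R,3R)-3-methyl-3-(3-oxopropyl)oxiran-2-yl]methyl}-5-[(1R,2S)-2-methyl-1-[(triethylsilyl)oxy]hept-6-yn-1-yl]oxolan-2-one
Conditions: Dess–Martin periodinane (1.3 equiv), pyridine, CH2Cl2, 0 °C → rt
Reagents that add atoms: none
Why: Buffered Dess–Martin oxidation of the primary alcohol gives the ynal without opening the oxirane.

Step 17
Reactants: 27 (4S,5R)-3-methylidene-4-{[(2R,3R)-3-methyl-3-(3-oxopropyl)oxiran-2-yl]methyl}-5-[(1R,2S)-2-methyl-1-[(triethylsilyl)oxy]hept-6-yn-1-yl]oxolan-2-one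
Product: 28 (1S,3R,5R,8R,13S,14R,15R)-5,13-dimethyl-9,18-dimethylidene-8,14-bis[(triethylsilyl)oxy]-4,16-dioxatricyclo[13.3.0.0(3,5)]octadecan-17-one
Conditions: Ni(cod)2 (20 mol%), trans-1,3-bis(2,6-diisopropylphenyl)-4,5-diphenyl-4,5-dihydroimidazolium tetrafluoroborate (22 mol%, whichever enantiomer sets C14 as R), KOtBu (22 mol%), Et3SiH (5 equiv), THF, 27 added by syringe pump over 10 h (final 0.004 M), 25 → 45 °C
Reagents that add atoms: triethylsilane, CC[SiH](CC)CC
Why: Proposed new method: a catalyst-controlled, exo-selective reductive ynal macrocyclization in which a zerovalent nickel centre carrying a bulky enantiopure C2-symmetric carbene binds the aldehyde and the terminal alkyne, oxidative cyclization forms the C1–C14 bond at the internal alkyne carbon because the large N-aryl groups push the tether away from nickel (exo mode, 14-membered ring, exocyclic CH2), the 4,5-diphenyl backbone gears the N-aryl groups so that one aldehyde face is blocked and C14 is set as R, and Si–H σ-bond metathesis followed by C–H reductive elimination releases the silyl ether; the closest known chemistry is the ligand-controlled exo-selective nickel–carbene macrocyclization of terminal ynals with achiral or racemic large carbenes and the enantioselective intermolecular aldehyde–alkyne reductive coupling with chiral carbenes.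

Step 18
Reactants: 28 (1S,3R,5R,8R,13S,14R,15R)-5,13-dimethyl-9,18-dimethylidene-8,14-bis[(triethylsilyl)oxy]-4,16-dioxatricyclo[13.3.0.0(3,5)]octadecan-17-one
Product: 29 (1S,3R,5R,8R,13S,14R,15R)-8,14-dihydroxy-5,13-dimethyl-9,18-dimethylidene-4,16-dioxatricyclo[13.3.0.0(3,5)]octadecan-17-one
Conditions: Et3N·3HF (12 equiv), THF, 0 °C → rt
Reagents that add atoms: none
Why: Silyl ether cleavage by nearly neutral fluoride removes both SiEt3 groups while avoiding acid-induced attack of the C14 hydroxyl on the oxirane and base-induced addition to the α-methylene lactone.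

## Compound list

1 | hept-6-yn-2-one | CC(=O)CCCC#C | starting material
2 | vinylmagnesium bromide | C=C[Mg]Br | starting material
3 | (3RS)-3-methyloct-1-en-7-yn-3-ol | C=CC(C)(O)CCCC#C | intermediate
4 | 3-methyloct-2-en-7-ynal (2E/2Z mixture) | O=CC=C(C)CCCC#C | intermediate
5 | (3S)-3-methyloct-7-ynal | C#CCCC[C@H](C)CC=O | intermediate
6 | (2R,3S)-2-(anilinooxy)-3-methyloct-7-ynal (aminoxy aldehyde) | C#CCCC[C@H](C)[C@@H](ONc1ccccc1)C=O | intermediate
7 | (2R,3S)-2-(anilinooxy)-3-methyloct-7-yn-1-ol | C#CCCC[C@H](C)[C@@H](ONc1ccccc1)CO | intermediate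
8 | (2R,3S)-3-methyloct-7-yne-1,2-diol | C#CCCC[C@H](C)[C@@H](O)CO | intermediate
9 | (2R,3S)-3-methyl-1,2-bis[(triethylsilyl)oxy]oct-7-yne | C#CCCC[C@H](C)[C@@H](O[Si](CC)(CC)CC)CO[Si](CC)(CC)CC | intermediate
10 | (2R,3S)-3-methyl-2-[(triethylsilyl)oxy]oct-7-ynal (fragment A) | C#CCCC[C@H](C)[C@@H](O[Si](CC)(CC)CC)C=O | intermediate
11 | pent-4-yn-1-ol | C#CCCCO | starting material
12 | 1-methoxy-4-[(pent-4-yn-1-yloxy)methyl]benzene | C#CCCCOCc1ccc(OC)cc1 | intermediate
13 | oxirane | C1CO1 | starting material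
14 | {(1E)-5-[(4-methoxybenzyl)oxy]-2-methylpent-1-en-1-yl}dimethylalumane (alkenylalane) | C[Al](C)/C=C(\C)CCCOCc1ccc(OC)cc1 | intermediate
15 | lithium butyl{(1E)-5-[(4-methoxybenzyl)oxy]-2-methylpent-1-en-1-yl}dimethylaluminate (lithium alanate) | [Li+].CCCC[Al-](C)(C)/C=C(\C)CCCOCc1ccc(OC)cc1 | intermediate
16 | (3E)-7-[(4-methoxybenzyl)oxy]-4-methylhept-3-en-1-ol | OCC/C=C(\C)CCCOCc1ccc(OC)cc1 | intermediate
17 | (3E)-7-[(4-methoxybenzyl)oxy]-4-methylhept-3-enal | O=CC/C=C(\C)CCCOCc1ccc(OC)cc1 | intermediate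
18 | methyl propiolate (methyl prop-2-ynoate) | C#CC(=O)OC | starting material
19 | methyl 2-[bis(2-methylpropyl)alumanyl]prop-2-enoate (vinylalane) | C=C(C(=O)OC)[Al](CC(C)C)CC(C)C | intermediate
20 | methyl (5E)-3-hydroxy-9-[(4-methoxybenzyl)oxy]-6-methyl-2-methylidenenon-5-enoate (racemic at C3) | C=C(C(=O)OC)C(O)C/C=C(\C)CCCOCc1ccc(OC)cc1 | intermediate
21 | methyl 3-hydroxy-4-{(2R,3R)-3-[3-[(4-methoxybenzyl)oxy]propyl]-3-methyloxiran-2-yl}-2-methylidenebutanoate (1:1 at C3) | C=C(C(=O)OC)C(O)C[C@H]1O[C@]1(C)CCCOCc2ccc(OC)cc2 | intermediate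
22 | methyl (2Z)-2-(bromomethyl)-4-{(2R,3R)-3-[3-[(4-methoxybenzyl)oxy]propyl]-3-methyloxiran-2-yl}but-2-enoate (fragment B) | COC(=O)/C(CBr)=C/C[C@H]1O[C@]1(C)CCCOCc2ccc(OC)cc2 | intermediate
23 | methyl (3S,4R,5R,6S)-3-({(2R,3R)-3-[3-[(4-methoxybenzyl)oxy]propyl]-3-methyloxiran-2-yl}methyl)-6-methyl-2-methylidene-5-[(triethylsilyl)oxy]-4-[(trimethylsilyl)oxy]undec-10-ynoate (silyl ether) | C#CCCC[C@H](C)[C@@H](O[Si](CC)(CC)CC)[C@H](O[Si](C)(C)C)[C@@H](C[C@H]1O[C@]1(C)CCCOCc2ccc(OC)cc2)C(=C)C(=O)OC | intermediate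
24 | methyl (3S,4R,5R,6S)-4-hydroxy-3-({(2R,3R)-3-[3-[(4-methoxybenzyl)oxy]propyl]-3-methyloxiran-2-yl}methyl)-6-methyl-2-methylidene-5-[(triethylsilyl)oxy]undec-10-ynoate (hydroxy ester) | C#CCCC[C@H](C)[C@@H](O[Si](CC)(CC)CC)[C@H](O)[C@@H](C[C@H]1O[C@]1(C)CCCOCc2ccc(OC)cc2)C(=C)C(=O)OC | intermediate
25 | (4S,5R)-4-({(2R,3R)-3-[3-[(4-methoxybenzyl)oxy]propyl]-3-methyloxiran-2-yl}methyl)-3-methylidene-5-[(1R,2S)-2-methyl-1-[(triethylsilyl)oxy]hept-6-yn-1-yl]oxolan-2-one | C#CCCC[C@H](C)[C@@H](O[Si](CC)(CC)CC)[C@@H]1OC(=O)C(=C)[C@@H]1C[C@H]2O[C@]2(C)CCCOCc3ccc(OC)cc3 | intermediate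
26 | (4S,5R)-4-{[(2R,3R)-3-(3-hydroxypropyl)-3-methyloxiran-2-yl]methyl}-3-methylidene-5-[(1R,2S)-2-methyl-1-[(triethylsilyl)oxy]hept-6-yn-1-yl]oxolan-2-one | C#CCCC[C@H](C)[C@@H](O[Si](CC)(CC)CC)[C@@H]1OC(=O)C(=C)[C@@H]1C[C@H]2O[C@]2(C)CCCO | intermediate
27 | (4S,5R)-3-methylidene-4-{[(2R,3R)-3-methyl-3-(3-oxopropyl)oxiran-2-yl]methyl}-5-[(1R,2S)-2-methyl-1-[(triethylsilyl)oxy]hept-6-yn-1-yl]oxolan-2-one | C#CCCC[C@H](C)[C@@H](O[Si](CC)(CC)CC)[C@@H]1OC(=O)C(=C)[C@@H]1C[C@H]2O[C@]2(C)CCC=O | intermediate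
28 | (1S,3R,5R,8R,13S,14R,15R)-5,13-dimethyl-9,18-dimethylidene-8,14-bis[(triethylsilyl)oxy]-4,16-dioxatricyclo[13.3.0.0(3,5)]octadecan-17-one | C=C1CCC[C@H](C)[C@@H](O[Si](CC)(CC)CC)[C@@H]2OC(=O)C(=C)[C@@H]2C[C@H]3O[C@]3(C)CC[C@H]1O[Si](CC)(CC)CC | intermediate
29 | (1S,3R,5R,8R,13S,14R,15R)-8,14-dihydroxy-5,13-dimethyl-9,18-dimethylidene-4,16-dioxatricyclo[13.3.0.0(3,5)]octadecan-17-one (CNP0124069.1) | C=C1CCC[C@H](C)[C@@H](O)[C@@H]2OC(=O)C(=C)[C@@H]2C[C@H]3O[C@]3(C)CC[C@H]1O | target

## Step count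

Total step count: 18.
Longest linear sequence: 12 steps (steps 1–7, then 14–18, from hept-6-yn-2-one). The other branch is 11 steps (steps 8–13, then 14–18).

## The three steps most likely to fail

**Step 17 (the proposed new macrocyclization).** Possible failures are coupling of the alkyne with the α-methylene lactone instead of the aldehyde, endo closure to the 15-membered E-alkene, simple hydrosilylation of the aldehyde, or poor facial control at C14. The fallback is the known catalytic asymmetric nickel/chromium Nozaki–Hiyama–Kishi macrocyclization of a 2-iodoalkene. It sets out from diol 8 and comes back to the route at target 29.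
- Diol 8 is hydroiodinated in the Markovnikov sense (NaI, Me3SiCl, H2O, MeCN, rt) to (2R,3S)-7-iodo-3-methyloct-7-ene-1,2-diol F1.
- Silylation as in step 6 gives the bis-silyl ether (2R,3S)-7-iodo-3-methyl-1,2-bis[(triethylsilyl)oxy]oct-7-ene F2, and the selective Swern oxidation of step 7 gives (2R,3S)-7-iodo-3-methyl-2-[(triethylsilyl)oxy]oct-7-enal F3.
- Union with 22 under the nickel-free conditions of step 14, which leave the alkenyl iodide untouched, gives the iodoalkenyl epoxy lactone F4.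
- DDQ and Dess–Martin oxidation as in steps 15 and 16 give the iodoalkenyl alcohol F5 and the iodoalkenyl aldehyde F6.
- Ring closure with CrCl2 (20 mol%), NiCl2(2,9-dimethyl-1,10-phenanthroline) (2 mol%), a Kishi-type chiral sulfonamide ligand, Mn, Cp2ZrCl2 and LiCl in MeCN at 0.003 M gives the 14R allylic alcohol, the mono-silylated macrocycle F7.
- Et3N·3HF as in step 18 then gives 29.

**Step 14 (fragment union).** The ligand must override the substrate, because an α-silyloxy aldehyde without chelation prefers the 6,7-anti adduct; Me3SiCl and chromium salts may also damage the oxirane. The fallback is a chelation-controlled indium Barbier reaction. It sets out from aldehyde 10 (with bromide 22) and comes back at lactone 25.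
- Aldehyde 10 is desilylated (Et3N·3HF, MeCN, 0 °C) to (2R,3S)-2-hydroxy-3-methyloct-7-ynal F8, which is used crude.
- In powder and 22 in THF–pH 7 aqueous buffer at rt give the adduct: the free hydroxyl chelates indium, which favours the 6,7-syn product, and the Z-bromide gives the 7,8-syn adduct. Lactonization gives the hydroxy lactone F9.
- Et3SiCl and imidazole convert F9 into 25.

**Step 13 (bromination with the oxirane already in place).** Bromide may open the trisubstituted oxirane here or during step 14. The fallback postpones the epoxidation until after the union. It sets out from alcohol 20 and comes back at lactone 25.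
- Alcohol 20 is brominated under the conditions of step 13 to methyl (2Z,5E)-2-(bromomethyl)-9-[(4-methoxybenzyl)oxy]-6-methylnona-2,5-dienoate F10.
- Union of F10 with 10 under the conditions of step 14 gives the alkene lactone F11.
- Shi epoxidation under the conditions of step 12 acts on the only electron-rich alkene of F11 and gives 25.

## Further compounds

F1 | step 17 | (2R,3S)-7-iodo-3-methyloct-7-ene-1,2-diol | C=C(I)CCC[C@H](C)[C@@H](O)CO
F2 | step 17 | (2R,3S)-7-iodo-3-methyl-1,2-bis[(triethylsilyl)oxy]oct-7-ene | C=C(I)CCC[C@H](C)[C@@H](O[Si](CC)(CC)CC)CO[Si](CC)(CC)CC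
F3 | step 17 | (2R,3S)-7-iodo-3-methyl-2-[(triethylsilyl)oxy]oct-7-enal | C=C(I)CCC[C@H](C)[C@@H](O[Si](CC)(CC)CC)C=O
F4 | step 17 | (4S,5R)-5-[(1R,2S)-6-iodo-2-methyl-1-[(triethylsilyl)oxy]hept-6-en-1-yl]-4-({(2R,3R)-3-[3-[(4-methoxybenzyl)oxy]propyl]-3-methyloxiran-2-yl}methyl)-3-methylideneoxolan-2-one | C=C(I)CCC[C@H](C)[C@@H](O[Si](CC)(CC)CC)[C@@H]1OC(=O)C(=C)[C@@H]1C[C@H]2O[C@]2(C)CCCOCc3ccc(OC)cc3
F5 | step 17 | (4S,5R)-4-{[(2R,3R)-3-(3-hydroxypropyl)-3-methyloxiran-2-yl]methyl}-5-[(1R,2S)-6-iodo-2-methyl-1-[(triethylsilyl)oxy]hept-6-en-1-yl]-3-methylideneoxolan-2-one | C=C(I)CCC[C@H](C)[C@@H](O[Si](CC)(CC)CC)[C@@H]1OC(=O)C(=C)[C@@H]1C[C@H]2O[C@]2(C)CCCO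
F6 | step 17 | (4S,5R)-5-[(1R,2S)-6-iodo-2-methyl-1-[(triethylsilyl)oxy]hept-6-en-1-yl]-3-methylidene-4-{[(2R,3R)-3-methyl-3-(3-oxopropyl)oxiran-2-yl]methyl}oxolan-2-one | C=C(I)CCC[C@H](C)[C@@H](O[Si](CC)(CC)CC)[C@@H]1OC(=O)C(=C)[C@@H]1C[C@H]2O[C@]2(C)CCC=O
F7 | step 17 | (1S,3R,5R,8R,13S,14R,15R)-8-hydroxy-5,13-dimethyl-9,18-dimethylidene-14-[(triethylsilyl)oxy]-4,16-dioxatricyclo[13.3.0.0(3,5)]octadecan-17-one | C=C1CCC[C@H](C)[C@@H](O[Si](CC)(CC)CC)[C@@H]2OC(=O)C(=C)[C@@H]2C[C@H]3O[C@]3(C)CC[C@H]1O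
F8 | step 14 | (2R,3S)-2-hydroxy-3-methyloct-7-ynal | C#CCCC[C@H](C)[C@@H](O)C=O
F9 | step 14 | (4S,5R)-5-[(1R,2S)-1-hydroxy-2-methylhept-6-yn-1-yl]-4-({(2R,3R)-3-[3-[(4-methoxybenzyl)oxy]propyl]-3-methyloxiran-2-yl}methyl)-3-methylideneoxolan-2-one | C#CCCC[C@H](C)[C@@H](O)[C@@H]1OC(=O)C(=C)[C@@H]1C[C@H]2O[C@]2(C)CCCOCc3ccc(OC)cc3
F10 | step 13 | methyl (2Z,5E)-2-(bromomethyl)-9-[(4-methoxybenzyl)oxy]-6-methylnona-2,5-dienoate | COC(=O)/C(CBr)=C/C/C=C(\C)CCCOCc1ccc(OC)cc1
F11 | step 13 | (4S,5R)-4-{(2E)-6-[(4-methoxybenzyl)oxy]-3-methylhex-2-en-1-yl}-3-methylidene-5-[(1R,2S)-2-methyl-1-[(triethylsilyl)oxy]hept-6-yn-1-yl]oxolan-2-one | C#CCCC[C@H](C)[C@@H](O[Si](CC)(CC)CC)[C@@H]1OC(=O)C(=C)[C@@H]1C/C=C(\C)CCCOCc2ccc(OC)cc2
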